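**Plan** (xanthanolide numbering; primed locants belong to the epoxide half; ring A = cycloheptane C1, C5–C10 of the hydroxylated half)

1. Retrosynthesis: the C1 hydroxyl is removed (γ-oxygenation of a β,γ-unsaturated ketone), then the cyclohexene is cut at C5–C13′ and C3–C11′ (Diels–Alder). This gives 8-epi-xanthatin and its 1β,5β-epoxide, so both halves come from one monomer.
2. The monomer is cut at C1–C2 (Heck), at the lactone carbonyl C12 (CO insertion) and, in ring A, at C5–C6 and C7–C8 (carbonyl ylide plus methyl vinyl ketone).
3. Enabling feature: in cycloheptane ring A the lactone O–CH carbon C8 and C5, the ring-fusion CH beside the carbinol carbon C1, are 1,4 to each other (C8–C7–C6–C5). The aldehyde oxygen of a cyclic ylide can therefore bridge them in an 8-oxabicyclo[3.2.1]octanone; its C8–O bond becomes the lactone oxygen and its C5–O bond is cut reductively.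
4. Forward order: diazo keto ester aldehyde chain → oxygen-bridged ring A → bridge opened and lactone ring closed → dienone monomer → epoxide → cyclohexene and spiro centre by cycloaddition → C1 hydroxyl.
5. Stereochemistry: C10 from an Evans alkylation; C7 and C8 from the ylide cycloaddition (anti to the C10 methyl, acetyl exo); C1′/C5′, C5, C11′ and C1 from attack on the β face of the cis-lactone cycloheptene, the convex face of the dienophile and axial oxygenation.

Key step: step 6

Assumption: metal enolates and catalyst-bound species (rhodium carbene, acylpalladium, samarium ketyl) count as reactive forms within one operation and are named in the Why lines, while every metal-free compound formed in a flask is numbered; the δ-hydroxy β-keto ester of step 3 equilibrates with its cyclic hemiketal and is drawn open-chain.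

Step 1
Reactants: 1 (R)-4-benzyl-3-propanoyl-1,3-oxazolidin-2-one; 2 allyl iodide
Product: 3 (R)-4-benzyl-3-[(2S)-2-methylpent-4-enoyl]-1,3-oxazolidin-2-one
Conditions: NaN(SiMe3)2, THF, −78 °C; then 2, −78 to −40 °C
Reagents that add atoms: none
Why: Evans asymmetric alkylation, in which the chelated Z-sodium enolate is allylated on the face away from the benzyl group of the (R)-auxiliary, setting the methyl-bearing centre (later C10) as S.

Step 2
Reactants: 3 (R)-4-benzyl-3-[(2S)-2-methylpent-4-enoyl]-1,3-oxazolidin-2-one
Product: 6 (S)-3-methyloxolan-2-one, via aldehyde imide 4 (not isolated), via hydroxy imide 5 (not isolated)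
Conditions: O3, CH2Cl2/MeOH, −78 °C; Me2S, −78 °C to rt; NaBH4, 0 °C; then TsOH·H2O (cat.), CH2Cl2, rt
Reagents that add atoms: ozone, [O-][O+]=O
Why: Ozonolysis with reductive work-up gives aldehyde 4, NaBH4 reduces it far faster than it attacks the imide, and the γ-hydroxy imide 5 lactonises by 5-exo acyl transfer with release of the auxiliary, the α-centre never meeting a base.

Step 3
Reactants: 6 (S)-3-methyloxolan-2-one; 7 tert-butyl acetate
Product: 8 tert-butyl (4S)-6-hydroxy-4-methyl-3-oxohexanoate
Conditions: LiN(iPr)2 (2.3 equiv), 7 (2.3 equiv), THF, −78 °C; then 6, −78 to −40 °C; AcOH quench at −78 °C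
Reagents that add atoms: none
Why: Crossed Claisen acylation of a lithium ester enolate by a lactone, in which addition to the lactone carbonyl at −78 °C outruns α-deprotonation and the second equivalent of enolate stores the product as its β-keto ester enolate, protecting the ketone from over-addition and the methyl centre from epimerisation.

Step 4
Reactants: 8 tert-butyl (4S)-6-hydroxy-4-methyl-3-oxohexanoate
Product: 9 tert-butyl (4S)-2-diazo-6-hydroxy-4-methyl-3-oxohexanoate
Conditions: 4-acetamidobenzenesulfonyl azide, Et3N, MeCN, 0 °C to rt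
Reagents that add atoms: 4-acetamidobenzenesulfonyl azide, CC(=O)Nc1ccc(cc1)S(=O)(=O)N=[N+]=[N-]
Why: Regitz diazo transfer to the active methylene of the open-chain β-keto ester, which drains the hemiketal equilibrium while the primary alcohol and the methyl centre are inert to Et3N and the sulfonyl azide.

Step 5
Reactants: 9 tert-butyl (4S)-2-diazo-6-hydroxy-4-methyl-3-oxohexanoate
Product: 10 tert-butyl (4S)-2-diazo-4-methyl-3,6-dioxohexanoate
Conditions: Dess–Martin periodinane, NaHCO3, CH2Cl2, 0 °C to rt; used at once
Reagents that add atoms: none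
Why: Dess–Martin oxidation of the primary alcohol under buffered, non-basic conditions, which acceptor/acceptor diazo compounds tolerate.

Step 6
Reactants: 10 tert-butyl (4S)-2-diazo-4-methyl-3,6-dioxohexanoate; 11 methyl vinyl ketone
Product: 13 tert-butyl (3S)-6-exo-acetyl-3-methyl-2-oxo-8-oxabicyclo[3.2.1]octane-1-carboxylate (methyl equatorial and on the same side of the carbocycle as O8), via carbonyl ylide 12 (not isolated)
Conditions: Rh2(OAc)4 (2 mol %), 11 (10 equiv, BHT-stabilised), PhCF3, 60 °C, slow addition of 10
Reagents that add atoms: none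
Why: Loss of N2 at divalent rhodium gives an electrophilic carbene that is captured by the aldehyde oxygen, closing the six-membered pyranone ring as carbonyl ylide 12 (ring closure by O-attack on the carbene carbon); 12 then undergoes a concerted, suprafacial (3+2) cycloaddition to 11 that forms C5–C6 and C7–C8 at once and so closes cycloheptane ring A together with the five-membered ring of the oxygen bridge. The closest known reaction type is the rhodium-catalysed tandem carbonyl ylide formation–cycloaddition of 2-diazo-3,6-dioxo esters with acceptor alkenes to 8-oxabicyclo[3.2.1]octan-2-ones. Regiochemistry follows the frontier orbitals: the ester-stabilised ylide carbon C5 (largest HOMO coefficient and the more hindered terminus) bonds to the CH2 of 11, and the aldehyde-derived C8 to the acetyl-bearing carbon. C5 and C8 are set by the C10 methyl, because the alkene adds to the half-chair ylide through a chair-like transition state with the methyl equatorial, that is anti to the methyl, which puts the methyl and the oxygen bridge on the same side of ring A; C7 is set by exo approach of the acetyl group, and as this centre is enolisable and exo is the more stable position, an endo fraction can be equilibrated with base. The step needs chemoselective capture of the carbene by the tethered aldehyde (six-membered ring formation is fast, and slow addition of 10 into excess 11 keeps 10 from acting as dipolarophile) as well as the regio-, exo- and face selectivity named above, the last being the least secured.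

Step 7
Reactants: 13 tert-butyl (3S)-6-exo-acetyl-3-methyl-2-oxo-8-oxabicyclo[3.2.1]octane-1-carboxylate
Product: 14 tert-butyl (3S)-3-methyl-2-oxo-6-exo-[1-(trifluoromethylsulfonyloxy)ethenyl]-8-oxabicyclo[3.2.1]octane-1-carboxylate
Conditions: KN(SiMe3)2 (1.05 equiv), THF, −78 °C; Comins' reagent, −78 °C
Reagents that add atoms: Comins' reagent (N-(5-chloropyridin-2-yl)bis(trifluoromethanesulfonyl)imide), Clc1ccc(nc1)N(S(=O)(=O)C(F)(F)F)S(=O)(=O)C(F)(F)F
Why: Kinetic enolate formation and O-triflation, in which the hindered amide takes a proton from the acetyl methyl group (the ring ketone has one hindered tertiary α-hydrogen and a quaternary α-carbon) and Comins' reagent traps the enolate at −78 °C before it can equilibrate towards C7, where β-elimination of the bridge would begin.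

Step 8
Reactants: 14 the bicyclic alkenyl triflate
Product: 15 tert-butyl 5-hydroxy-3-methyl-2-oxo-6-[1-(trifluoromethylsulfonyloxy)ethenyl]cycloheptane-1-carboxylate (3-methyl, 5-hydroxyl and 6-alkenyl all cis; C1 epimers)
Conditions: SmI2 (2.5 equiv), THF/MeOH, −78 °C
Reagents that add atoms: none
Why: SmI2 reduction of an α-alkoxy ketone, in which the ketyl expels the oxygen at C5 (also α to the ester), a second electron gives the samarium enolate and methanol protonates it, so the bridge opens with the C8–O bond intact as a hydroxyl cis to the C7 side chain while the alkenyl triflate is inert to SmI2 without additive at −78 °C.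

Step 9
Reactants: 15 the hydroxy β-keto ester alkenyl triflate
Product: 16 tert-butyl 7-methyl-3-methylidene-2,6-dioxooctahydro-2H-cyclohepta[b]furan-5-carboxylate (cis-fused lactone; H-3a, H-7 and H-8a on one face; C5 epimers)
Conditions: Pd(PPh3)4 (10 mol %), CO (1 atm), Et3N, MeCN, 60 °C
Reagents that add atoms: carbon monoxide, [C-]#[O+]
Why: Palladium-catalysed carbonylative lactonisation, in which oxidative addition of zerovalent palladium into the alkenyl triflate, CO insertion and 5-exo capture of the acylpalladium by the cis C8 hydroxyl give the cis-fused α-methylene γ-lactone without forming a stereocentre.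

Step 10
Reactants: 16 the lactone β-keto tert-butyl ester
Product: 18 7-methyl-3-methylidenehexahydro-2H-cyclohepta[b]furan-2,6(3H)-dione (cis-fused; H-3a, H-7 and H-8a on one face), via keto acid 17 (not isolated)
Conditions: CF3CO2H/CH2Cl2 (1:4), 0 °C to rt; then toluene, 80 °C
Reagents that add atoms: none
Why: Acidolysis of the tert-butyl ester (the reason for choosing this ester) and thermal decarboxylation of β-keto acid 17 through a six-membered transition state turn C5 into a methylene group under acidic conditions that the methylene lactone tolerates.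

Step 11
Reactants: 18 the keto lactone
Product: 19 7-methyl-3-methylidene-2-oxo-3,3a,4,7,8,8a-hexahydro-2H-cyclohepta[b]furan-6-yl trifluoromethanesulfonate (C1=C5 enol triflate; stereocentres as in 18)
Conditions: LiN(SiMe3)2 (1.1 equiv), THF, −78 °C; Comins' reagent, −78 °C
Reagents that add atoms: Comins' reagent (N-(5-chloropyridin-2-yl)bis(trifluoromethanesulfonyl)imide), Clc1ccc(nc1)N(S(=O)(=O)C(F)(F)F)S(=O)(=O)C(F)(F)F
Why: Kinetic enol triflate formation, in which the amide deprotonates the C5 methylene rather than the methyl-bearing C10 methine, the methylene lactone offers no acidic hydrogen and is not attacked by the hindered amide at −78 °C, and Comins' reagent triflates the lithium enolate at low temperature.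

Step 12
Reactants: 19 the ring alkenyl triflate; 11 methyl vinyl ketone
Product: 20 8-epi-xanthatin (cis-fused α-methylene lactone with H-7, H-8 and H-10 all α; C1=C5 and (E)-C2=C3 dienone)
Conditions: Pd(OAc)2 (5 mol %), PPh3 (10 mol %), Et3N, 11 (5 equiv), DMF, 60 °C
Reagents that add atoms: none
Why: Heck reaction, in which oxidative addition into the alkenyl triflate, syn-carbopalladation of the monosubstituted acceptor alkene 11 (faster than that of the 1,1-disubstituted methylene lactone and favoured by the excess of 11) and syn β-hydride elimination give the (E)-dienone.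

Step 13
Reactants: 20 8-epi-xanthatin
Product: 21 8-epi-xanthatin 1β,5β-epoxide (epoxide oxygen on the face of the C10 methyl and the lactone oxygen)
Conditions: 3-chloroperoxybenzoic acid (1.05 equiv), NaHCO3, CH2Cl2, 0 °C
Reagents that add atoms: 3-chloroperoxybenzoic acid, OOC(=O)c1cccc(Cl)c1
Why: Prilezhaev epoxidation of the trisubstituted C1=C5 bond, the only alkene not attached directly to a carbonyl group and therefore the most electron-rich, with the peracid expected on the β face because C7 and C9 of the chair-like ring screen the α face, which sets C1 and C5; an α-epoxide would be a separable diastereomer.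

Step 14
Reactants: 20 8-epi-xanthatin; 21 8-epi-xanthatin 1β,5β-epoxide
Product: 22 Diels–Alder adduct (cyclohexene C1=C2; H-5 α; acetyl at C3 cis to C6 and to the lactone carbonyl C12′; spiro C11′ bonded to C3 on the face of H-7′)
Conditions: 21 (3 equiv, excess recovered), BHT (cat.), toluene (2 M), 90 °C, sealed tube, dark
Reagents that add atoms: none
Why: Thermal Diels–Alder reaction of the s-cis C5=C1–C2=C3 diene of 20 with the exocyclic methylene of 21, in which the acyl-bearing terminus C3 bonds to the substituted dienophile carbon C11′ ("ortho" rule), the lactone carbonyl is endo, the dienophile is attacked on its convex face (that of H-7′) and the diene on its β face at C5, setting C5, C3 and the spiro centre C11′.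

Step 15
Reactants: 22 the Diels–Alder adduct
Product: 24 the target (1β-hydroxy, C2=C3 enone, trans-fused at C1/C5), via hydroperoxide 23 (not isolated)
Conditions: DBU (1.2 equiv), O2 (1 atm), P(OEt)3 (2 equiv), MeCN, −20 to 0 °C
Reagents that add atoms: dioxygen, O=O
Why: Vinylogous (γ) autoxidation of a β,γ-unsaturated ketone, in which DBU removes the doubly activated C3 hydrogen, the dienolate takes up O2 at C1 and the phosphite reduces hydroperoxide 23 in situ; oxygen should enter axially, anti to the pseudo-axial H-5 and away from the axial C7′ on the other face, giving the β-hydroxyl of the trans ring fusion.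

**Compound list**

1 | (R)-4-benzyl-3-propanoyl-1,3-oxazolidin-2-one | CCC(=O)N1[C@H](Cc2ccccc2)COC1=O | starting material
2 | allyl iodide (3-iodoprop-1-ene) | C=CCI | starting material
3 | (R)-4-benzyl-3-[(2S)-2-methylpent-4-enoyl]-1,3-oxazolidin-2-one | C=CC[C@H](C)C(=O)N1[C@H](Cc2ccccc2)COC1=O | intermediate
4 | aldehyde imide, (R)-4-benzyl-3-[(2S)-2-methyl-4-oxobutanoyl]-1,3-oxazolidin-2-one | O=CC[C@H](C)C(=O)N1[C@H](Cc2ccccc2)COC1=O | intermediate (not isolated)
5 | hydroxy imide, (R)-4-benzyl-3-[(2S)-4-hydroxy-2-methylbutanoyl]-1,3-oxazolidin-2-one | OCC[C@H](C)C(=O)N1[C@H](Cc2ccccc2)COC1=O | intermediate (not isolated)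
6 | (S)-3-methyloxolan-2-one | C[C@H]1CCOC1=O | intermediate
7 | tert-butyl acetate | CC(=O)OC(C)(C)C | starting material
8 | tert-butyl (4S)-6-hydroxy-4-methyl-3-oxohexanoate | CC(C)(C)OC(=O)CC(=O)[C@@H](C)CCO | intermediate
9 | tert-butyl (4S)-2-diazo-6-hydroxy-4-methyl-3-oxohexanoate | CC(C)(C)OC(=O)C(=[N+]=[N-])C(=O)[C@@H](C)CCO | intermediate
10 | tert-butyl (4S)-2-diazo-4-methyl-3,6-dioxohexanoate (key-step precursor) | CC(C)(C)OC(=O)C(=[N+]=[N-])C(=O)[C@@H](C)CC=O | intermediate
11 | methyl vinyl ketone (but-3-en-2-one) | C=CC(C)=O | starting material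
12 | carbonyl ylide, (4S)-2-(tert-butoxycarbonyl)-4-methyl-3-oxo-4,5-dihydro-3H-pyran-1-ium-2-ide | CC(C)(C)OC(=O)[C-]1[O+]=CC[C@H](C)C1=O | intermediate (not isolated)
13 | tert-butyl (3S)-6-exo-acetyl-3-methyl-2-oxo-8-oxabicyclo[3.2.1]octane-1-carboxylate (key-step product) | CC(C)(C)OC(=O)[C@]12C[C@H](C(C)=O)[C@H](O1)C[C@H](C)C2=O | intermediate
14 | tert-butyl (3S)-3-methyl-2-oxo-6-exo-[1-(trifluoromethylsulfonyloxy)ethenyl]-8-oxabicyclo[3.2.1]octane-1-carboxylate | CC(C)(C)OC(=O)[C@]12C[C@H](C(=C)OS(=O)(=O)C(F)(F)F)[C@H](O1)C[C@H](C)C2=O | intermediate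
15 | tert-butyl 5-hydroxy-3-methyl-2-oxo-6-[1-(trifluoromethylsulfonyloxy)ethenyl]cycloheptane-1-carboxylate (3,5,6-substituents all cis) | C=C(OS(=O)(=O)C(F)(F)F)[C@H]1CC(C(=O)OC(C)(C)C)C(=O)[C@@H](C)C[C@H]1O | intermediate
16 | tert-butyl 7-methyl-3-methylidene-2,6-dioxooctahydro-2H-cyclohepta[b]furan-5-carboxylate (cis-fused) | C=C1C(=O)O[C@@H]2C[C@H](C)C(=O)C(C(=O)OC(C)(C)C)C[C@H]12 | intermediate
17 | 7-methyl-3-methylidene-2,6-dioxooctahydro-2H-cyclohepta[b]furan-5-carboxylic acid | C=C1C(=O)O[C@@H]2C[C@H](C)C(=O)C(C(=O)O)C[C@H]12 | intermediate (not isolated)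
18 | 7-methyl-3-methylidenehexahydro-2H-cyclohepta[b]furan-2,6(3H)-dione (cis-fused) | C=C1C(=O)O[C@@H]2C[C@H](C)C(=O)CC[C@H]12 | intermediate
19 | 7-methyl-3-methylidene-2-oxo-3,3a,4,7,8,8a-hexahydro-2H-cyclohepta[b]furan-6-yl trifluoromethanesulfonate | C=C1C(=O)O[C@@H]2C[C@H](C)C(OS(=O)(=O)C(F)(F)F)=CC[C@H]12 | intermediate
20 | 8-epi-xanthatin | C=C1C(=O)O[C@@H]2C[C@H](C)C(/C=C/C(C)=O)=CC[C@H]12 | intermediate
21 | 8-epi-xanthatin 1β,5β-epoxide | C=C1C(=O)O[C@@H]2C[C@H](C)[C@]3(/C=C/C(C)=O)O[C@@H]3C[C@H]12 | intermediate
22 | Diels–Alder adduct of 20 and 21 (C1=C2 alkene, 3-acetyl, spiro C11′) | C=C1C(=O)O[C@@H]2C[C@H](C)C3=C[C@H](C(C)=O)[C@@]4(C[C@@H]3C[C@H]12)C(=O)O[C@@H]1C[C@H](C)[C@]2(/C=C/C(C)=O)O[C@@H]2C[C@@H]14 | intermediate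
23 | C1 β-hydroperoxide of the target skeleton | C=C1C(=O)O[C@@H]2C[C@H](C)[C@@]3(OO)C=C(C(C)=O)[C@@]4(C[C@@H]3C[C@H]12)C(=O)O[C@@H]1C[C@H](C)[C@]2(/C=C/C(C)=O)O[C@@H]2C[C@@H]14 | intermediate (not isolated)
24 | CNP0177598.1 | C=C1C(=O)O[C@@H]2C[C@H](C)[C@@]3(O)C=C(C(C)=O)[C@@]4(C[C@@H]3C[C@H]12)C(=O)O[C@@H]1C[C@H](C)[C@]2(/C=C/C(C)=O)O[C@@H]2C[C@@H]14 | target

**Total step count:** 15. **Longest linear sequence:** 15 steps (steps 1 to 15; step 13 converts part of 20 into the second cycloaddition partner).

**Steps most likely to fail**

Step 15. Oxygen capture by the dienolate may be unselective between the two faces of C1, or the dienolate may be protonated at C1 to the conjugated enone before oxygen arrives, and the base may also attack the methylene lactones. The fallback delivers the oxygen from a hydroxyl group instead and sets out from 20. Luche reduction (NaBH4, CeCl3·7H2O, MeOH, −78 °C) gives the C4 carbinol, dienol F1, as an epimer mixture. Heating F1 with 21 as in step 14 gives the cycloadduct alcohol F2, whose carbinol-bearing chain at C3 stands on the β face of the new cyclohexene. VO(acac)2 and tert-butyl hydroperoxide then epoxidise the C1=C2 bond on that face under the direction of the homoallylic hydroxyl, giving the epoxy alcohol F3. Dess–Martin oxidation leads to the β,γ-epoxy ketone F4, which Et3N opens by E1cB elimination to the γ-hydroxy enone, returning to the route at 24.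

Step 14. Compound 20 is diene and dienophile at once, so its self-dimerisation may outrun the cross-addition, and two electron-poor partners may react so slowly that the material is lost through the methylene lactones. The fallback masks the dienophile of the diene partner and sets out from 20. Conjugate addition of thiophenol (Et3N cat., CH2Cl2, 0 °C) gives the sulfide F5, which cannot dimerise and can be heated with 21 for long periods or under pressure to give the sulfide cycloadduct F6. NaIO4 in aqueous methanol oxidises F6 to the sulfoxide F7, and thermal syn-elimination (toluene, 110 °C, CaCO3) restores the exocyclic methylene, returning to the route at 22.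

Step 13. The pseudo-axial C10 methyl may steer the peracid to the α face, giving mainly the wrong epoxide. The fallback inverts the face by way of a halohydrin and sets out from 20. N-Bromosuccinimide in aqueous THF forms the bromonium ion on the face the electrophile prefers (α), and water opens it anti at C1 to give the bromohydrin F8. DBU then closes the epoxide by SN2 displacement of bromide at C5, so the oxygen ends on the β face, returning to the route at 21.

**Further compounds**

F1 | step 15 | dienol, 4-hydroxy analogue of 8-epi-xanthatin (C4 epimers) | C=C1C(=O)O[C@@H]2C[C@H](C)C(/C=C/C(C)O)=CC[C@H]12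
F2 | step 15 | cycloadduct alcohol, 22 with C4 hydroxyl in place of the C4 ketone | C=C1C(=O)O[C@@H]2C[C@H](C)C3=C[C@H](C(C)O)[C@@]4(C[C@@H]3C[C@H]12)C(=O)O[C@@H]1C[C@H](C)[C@]2(/C=C/C(C)=O)O[C@@H]2C[C@@H]14
F3 | step 15 | epoxy alcohol, 1β,2β-epoxide of F2 | C=C1C(=O)O[C@@H]2C[C@H](C)[C@]36O[C@@H]6[C@H](C(C)O)[C@@]4(C[C@@H]3C[C@H]12)C(=O)O[C@@H]1C[C@H](C)[C@]2(/C=C/C(C)=O)O[C@@H]2C[C@@H]14
F4 | step 15 | β,γ-epoxy ketone, 1β,2β-epoxide of 22 | C=C1C(=O)O[C@@H]2C[C@H](C)[C@]36O[C@@H]6[C@H](C(C)=O)[C@@]4(C[C@@H]3C[C@H]12)C(=O)O[C@@H]1C[C@H](C)[C@]2(/C=C/C(C)=O)O[C@@H]2C[C@@H]14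
F5 | step 14 | sulfide, 13-(phenylsulfanyl)-11,13-dihydro-8-epi-xanthatin (C11 epimers) | c1ccccc1SCC1C(=O)O[C@@H]2C[C@H](C)C(/C=C/C(C)=O)=CC[C@H]12
F6 | step 14 | sulfide cycloadduct, 22 with the methylene of the diene half masked as CH–CH2SPh | c1ccccc1SCC1C(=O)O[C@@H]2C[C@H](C)C3=C[C@H](C(C)=O)[C@@]4(C[C@@H]3C[C@H]12)C(=O)O[C@@H]1C[C@H](C)[C@]2(/C=C/C(C)=O)O[C@@H]2C[C@@H]14
F7 | step 14 | sulfoxide of F6 | c1ccccc1S(=O)CC1C(=O)O[C@@H]2C[C@H](C)C3=C[C@H](C(C)=O)[C@@]4(C[C@@H]3C[C@H]12)C(=O)O[C@@H]1C[C@H](C)[C@]2(/C=C/C(C)=O)O[C@@H]2C[C@@H]14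
F8 | step 13 | bromohydrin, 5α-bromo-1β-hydroxy-1,5-dihydro-8-epi-xanthatin | C=C1C(=O)O[C@@H]2C[C@H](C)[C@@](O)(/C=C/C(C)=O)[C@@H](Br)C[C@H]12
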